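**Strategy.** Everything rests on cutting the seven-membered enoate lactone into a malonic half ester of a thiolactate and acrolein. The key step exploits that the lactone α-carbon (C=) and the methyl-bearing quaternary O–C carbon of this ring are 1,4-related across the ester C(=O)–O and bridged by CH=, CH2, CH2: in one pot an asymmetric phase-transfer Michael addition builds the quaternary stereocentre and a decarboxylative Knoevenagel–Doebner condensation closes the lactone with its C=C bond. The precursor is an acyclic mixture of four stereoisomers that converges on one lactone. Thioester-to-enone coupling and an intramolecular Still–Gennari olefination then close the fourteen-membered carbocycle.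

Key step: step 9

Assumption: racemic 2-bromopropanoyl bromide is used because both C–H stereocentres of the key-step precursor are erased in the key step; the pseudoenantiomer of the phase-transfer catalyst that leads to the (S)-lactone is to be selected in a screen.

Step 1
Reactants: 1 4-bromobut-1-yne; 2 methyl chloroformate
Product: 3 methyl 5-bromopent-2-ynoate
Conditions: n-BuLi, THF, −78 °C; then 2, −78 → 0 °C
Reagents that add atoms: methyl chloroformate (2), COC(=O)Cl
Why: Deprotonation of the terminal alkyne and C-acylation of the lithium acetylide with the chloroformate should be fast at −78 °C, where the primary bromide is inert.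

Step 2
Reactants: 3 methyl 5-bromopent-2-ynoate; 4 isopropylmagnesium chloride
Product: 5 methyl (2E)-5-bromo-3-(propan-2-yl)pent-2-enoate
Conditions: 4, CuBr·SMe2 (1.2 equiv), THF, −78 °C; then NH4Cl/MeOH at −78 °C
Reagents that add atoms: isopropylmagnesium chloride (4), CC(C)[Mg]Cl
Why: syn-Carbocupration of the ynoate (organocopper conjugate addition) and cold protonation of the alkenylcopper with retention should place H cis to isopropyl, so the ester ends cis to the bromoethyl chain and the alkene geometry is fixed.

Step 3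
Reactants: 5 methyl (2E)-5-bromo-3-(propan-2-yl)pent-2-enoate
Product: 6 (2E)-5-bromo-3-(propan-2-yl)pent-2-en-1-ol
Conditions: iBu2AlH (2.2 equiv), CH2Cl2, −78 °C; aqueous potassium sodium tartrate
Reagents that add atoms: none
Why: 1,2-Reduction of the enoate by the aluminium hydride should give the allylic alcohol without touching the alkyl bromide or the alkene geometry.

Step 4
Reactants: 6 (2E)-5-bromo-3-(propan-2-yl)pent-2-en-1-ol; 7 tert-butyl(chloro)diphenylsilane
Product: 8 {[(2E)-5-bromo-3-(propan-2-yl)pent-2-en-1-yl]oxy}(tert-butyl)diphenylsilane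
Conditions: 7, imidazole, DMF, 0 °C → rt
Reagents that add atoms: tert-butyl(chloro)diphenylsilane (7), CC(C)(C)[Si](Cl)(c1ccccc1)c1ccccc1
Why: Silyl ether protection; the bulky diphenylsilyl ether is chosen because it should survive the later acid, hydroxide and amine steps.

Step 5
Reactants: 8 silyl ether bromide; 9 tert-butyl hydrogen malonate
Product: 10 (5E)-2-(tert-butoxycarbonyl)-7-[(tert-butyldiphenylsilyl)oxy]-5-(propan-2-yl)hept-5-enoic acid (racemic)
Conditions: 9, LiN(iPr)2 (2.1 equiv), THF, −78 → 0 °C; then 8, NaI (cat.), DMPU, 0 °C → rt; aqueous citric acid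
Reagents that add atoms: tert-butyl hydrogen malonate (9), CC(C)(C)OC(=O)CC(=O)O
Why: C-Alkylation of the dianion of the malonic half ester (enolate alkylation) with the primary halide should give the mono-acid directly.

Step 6
Reactants: 11 2-bromopropanoyl bromide (racemic); 12 ethanethiol
Product: 13 S-ethyl 2-bromopropanethioate (racemic)
Conditions: 12, pyridine, CH2Cl2, 0 °C
Reagents that add atoms: ethanethiol (12), CCS
Why: Acylation of the thiol by the acid bromide (thioester formation) should be much faster than displacement of the α-bromide.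

Step 7
Reactants: 10 malonic half ester acid; 13 S-ethyl 2-bromopropanethioate
Product: 14 1-tert-butyl 3-[1-(ethylsulfanyl)-1-oxopropan-2-yl] 2-{(3E)-5-[(tert-butyldiphenylsilyl)oxy]-3-(propan-2-yl)pent-3-en-1-yl}propanedioate (mixture of diastereomers)
Conditions: iPr2NEt, DMF, rt
Reagents that add atoms: none
Why: SN2 O-alkylation of the carboxylate by the α-bromo thioester, under a base too weak to enolise the malonate, should give the α-acyloxy thioester.

Step 8
Reactants: 14 mixed malonate
Product: 15 (5E)-7-[(tert-butyldiphenylsilyl)oxy]-2-({[1-(ethylsulfanyl)-1-oxopropan-2-yl]oxy}carbonyl)-5-(propan-2-yl)hept-5-enoic acid (four stereoisomers)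
Conditions: CF3CO2H/CH2Cl2 (1:4), 0 °C, short contact
Reagents that add atoms: none
Why: Acidolysis of the tert-butyl ester (loss of isobutene) should free the malonic half acid while thioester and diphenylsilyl ether persist.

Step 9
Reactants: 15 malonic half acid; 16 acrolein
Product: 18 S-ethyl (2S)-6-{(3E)-5-[(tert-butyldiphenylsilyl)oxy]-3-(propan-2-yl)pent-3-en-1-yl}-2-methyl-7-oxo-2,3,4,7-tetrahydrooxepine-2-carbothioate, via Michael adduct aldehyde 17 (not isolated)
Conditions: CsOH·H2O (2.2 equiv), O-allyl-N-(9-anthracenylmethyl)cinchonidinium bromide or its cinchoninium pseudoenantiomer (10 mol%), 16 (1.3 equiv), toluene/CH2Cl2, −40 °C; then AcOH, pyridine, piperidine (0.3 equiv), 45 °C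
Reagents that add atoms: acrolein (16), C=CC=O
Why: Proposed new method: Solid CsOH with the chiral ammonium salt should deprotonate the thioester α-C–H that carries the acyloxy group (the malonate C–H is masked as its carboxylate and the thioester has no other enolisable position), and the ammonium enolate adds 1,4 to acrolein to form the quaternary-C–CH2 bond of aldehyde 17; after buffering with acetic acid, piperidine converts the aldehyde into an iminium ion that is attacked by the malonic half ester, and loss of CO2 and piperidine from the Mannich-type adduct forms the C=C bond. The closest known reaction types are the phase-transfer-catalysed asymmetric Michael addition of α-oxygenated carbonyl enolates (glycolate type) and the Knoevenagel–Doebner condensation of substituted malonic half esters, whose combination on an α-(malonyloxy) thioester has not been described. The seven-membered lactone is closed in the condensation by 7-exo-trig attack of the malonate carbon on the exocyclic iminium carbon, and the ring forces the lactone carbonyl and the ring CH2 to be cis on the new double bond. The quaternary stereocentre is set in the Michael step by the chiral ammonium cation, which shields one face of the planar enolate in a contact ion pair, so that all four stereoisomers of 15 converge on one lactone. The step needs C- over O-alkylation and 1,4- over 1,2-addition, which the soft ammonium enolate should secure, and condensation at the malonate carbon only, which is secured because decarboxylation activates that position while the quaternary carbon can no longer enolise.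

Step 10
Reactants: 18 lactone thioester; 19 tributyl(vinyl)stannane
Product: 20 (7S)-3-{(3E)-5-[(tert-butyldiphenylsilyl)oxy]-3-(propan-2-yl)pent-3-en-1-yl}-7-methyl-7-(prop-2-enoyl)-6,7-dihydrooxepin-2(5H)-one
Conditions: 19, Pd2(dba)3 (2.5 mol%), P(2-furyl)3, Cu(O2PPh2) (1.3 equiv), THF, 45 °C
Reagents that add atoms: tributyl(vinyl)stannane (19), C=C[Sn](CCCC)(CCCC)CCCC
Why: The Liebeskind–Srogl thioester–stannane coupling runs under neutral conditions and should turn the thioester into the vinyl ketone without touching lactone, enoate or silyl ether.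

Step 11
Reactants: 20 vinyl ketone; 21 methyl 2-[bis(2,2,2-trifluoroethoxy)phosphoryl]acetate
Product: 22 methyl 2-[bis(2,2,2-trifluoroethoxy)phosphoryl]-5-[(2S)-6-{(3E)-5-[(tert-butyldiphenylsilyl)oxy]-3-(propan-2-yl)pent-3-en-1-yl}-2-methyl-7-oxo-2,3,4,7-tetrahydrooxepin-2-yl]-5-oxopentanoate (epimers at the phosphonate carbon)
Conditions: 21 (2 equiv), DBU (0.1 equiv), THF, 0 °C
Reagents that add atoms: methyl 2-[bis(2,2,2-trifluoroethoxy)phosphoryl]acetate (21), COC(=O)CP(=O)(OCC(F)(F)F)OCC(F)(F)F
Why: Michael addition of the phosphonoacetate carbanion to the unhindered vinyl ketone should be far faster than addition to the trisubstituted enoate lactone, and excess 21 suppresses double addition.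

Step 12
Reactants: 22 silyl ether phosphonate
Product: 23 methyl 2-[bis(2,2,2-trifluoroethoxy)phosphoryl]-5-{(2S)-6-[(3E)-5-hydroxy-3-(propan-2-yl)pent-3-en-1-yl]-2-methyl-7-oxo-2,3,4,7-tetrahydrooxepin-2-yl}-5-oxopentanoate
Conditions: HF·pyridine, THF/pyridine, 0 °C → rt
Reagents that add atoms: none
Why: Buffered fluoride desilylation should free the allylic alcohol and leave the trifluoroethyl phosphonate and the lactone intact.

Step 13
Reactants: 23 allylic alcohol
Product: 24 methyl 2-[bis(2,2,2-trifluoroethoxy)phosphoryl]-5-{(2S)-2-methyl-7-oxo-6-[(3E)-5-oxo-3-(propan-2-yl)pent-3-en-1-yl]-2,3,4,7-tetrahydrooxepin-2-yl}-5-oxopentanoate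
Conditions: activated MnO2, CH2Cl2, rt
Reagents that add atoms: none
Why: Chemoselective allylic oxidation on MnO2 should give the enal under neutral conditions that neither isomerise the trisubstituted alkene nor deprotonate the phosphonate.

Step 14
Reactants: 24 enal phosphonate
Product: 25 ketoemblide
Conditions: KN(SiMe3)2 (1.05 equiv), 18-crown-6, THF, −78 → −40 °C, high dilution, slow addition
Reagents that add atoms: none
Why: The intramolecular Still–Gennari (Z-selective Horner–Wadsworth–Emmons) olefination should close the fourteen-membered ring, since the trifluoroethyl phosphonate places the ester cis to the diene carbon, which is also the less strained trans ring olefin.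

**Compound list**
1 | 4-bromobut-1-yne | C#CCCBr | starting material
2 | methyl chloroformate | COC(=O)Cl | starting material
3 | methyl 5-bromopent-2-ynoate | COC(=O)C#CCCBr | intermediate
4 | isopropylmagnesium chloride | CC(C)[Mg]Cl | starting material
5 | methyl (2E)-5-bromo-3-(propan-2-yl)pent-2-enoate | COC(=O)/C=C(/C(C)C)CCBr | intermediate
6 | (2E)-5-bromo-3-(propan-2-yl)pent-2-en-1-ol | OC/C=C(/C(C)C)CCBr | intermediate
7 | tert-butyl(chloro)diphenylsilane | CC(C)(C)[Si](Cl)(c1ccccc1)c1ccccc1 | starting material
8 | {[(2E)-5-bromo-3-(propan-2-yl)pent-2-en-1-yl]oxy}(tert-butyl)diphenylsilane | CC(C)(C)[Si](OC/C=C(/C(C)C)CCBr)(c1ccccc1)c1ccccc1 | intermediate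
9 | tert-butyl hydrogen malonate | CC(C)(C)OC(=O)CC(=O)O | starting material
10 | (5E)-2-(tert-butoxycarbonyl)-7-[(tert-butyldiphenylsilyl)oxy]-5-(propan-2-yl)hept-5-enoic acid, racemic | CC(C)(C)OC(=O)C(CC/C(C(C)C)=C\CO[Si](c1ccccc1)(c1ccccc1)C(C)(C)C)C(=O)O | intermediate
11 | 2-bromopropanoyl bromide, racemic | CC(Br)C(=O)Br | starting material
12 | ethanethiol | CCS | starting material
13 | S-ethyl 2-bromopropanethioate, racemic | CCSC(=O)C(C)Br | intermediate
14 | 1-tert-butyl 3-[1-(ethylsulfanyl)-1-oxopropan-2-yl] 2-{(3E)-5-[(tert-butyldiphenylsilyl)oxy]-3-(propan-2-yl)pent-3-en-1-yl}propanedioate, mixture of diastereomers | CCSC(=O)C(C)OC(=O)C(CC/C(C(C)C)=C\CO[Si](c1ccccc1)(c1ccccc1)C(C)(C)C)C(=O)OC(C)(C)C | intermediate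
15 | (5E)-7-[(tert-butyldiphenylsilyl)oxy]-2-({[1-(ethylsulfanyl)-1-oxopropan-2-yl]oxy}carbonyl)-5-(propan-2-yl)hept-5-enoic acid, four stereoisomers | CCSC(=O)C(C)OC(=O)C(CC/C(C(C)C)=C\CO[Si](c1ccccc1)(c1ccccc1)C(C)(C)C)C(=O)O | intermediate
16 | acrolein | C=CC=O | starting material
17 | (5E)-7-[(tert-butyldiphenylsilyl)oxy]-2-({[(2S)-1-(ethylsulfanyl)-2-methyl-1,5-dioxopentan-2-yl]oxy}carbonyl)-5-(propan-2-yl)hept-5-enoic acid, epimers at the malonate carbon | CCSC(=O)[C@](C)(CCC=O)OC(=O)C(CC/C(C(C)C)=C\CO[Si](c1ccccc1)(c1ccccc1)C(C)(C)C)C(=O)O | intermediate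
18 | S-ethyl (2S)-6-{(3E)-5-[(tert-butyldiphenylsilyl)oxy]-3-(propan-2-yl)pent-3-en-1-yl}-2-methyl-7-oxo-2,3,4,7-tetrahydrooxepine-2-carbothioate | CCSC(=O)[C@]1(C)CCC=C(CC/C(C(C)C)=C\CO[Si](c2ccccc2)(c2ccccc2)C(C)(C)C)C(=O)O1 | intermediate
19 | tributyl(vinyl)stannane | C=C[Sn](CCCC)(CCCC)CCCC | starting material
20 | (7S)-3-{(3E)-5-[(tert-butyldiphenylsilyl)oxy]-3-(propan-2-yl)pent-3-en-1-yl}-7-methyl-7-(prop-2-enoyl)-6,7-dihydrooxepin-2(5H)-one | C=CC(=O)[C@]1(C)CCC=C(CC/C(C(C)C)=C\CO[Si](c2ccccc2)(c2ccccc2)C(C)(C)C)C(=O)O1 | intermediate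
21 | methyl 2-[bis(2,2,2-trifluoroethoxy)phosphoryl]acetate | COC(=O)CP(=O)(OCC(F)(F)F)OCC(F)(F)F | starting material
22 | methyl 2-[bis(2,2,2-trifluoroethoxy)phosphoryl]-5-[(2S)-6-{(3E)-5-[(tert-butyldiphenylsilyl)oxy]-3-(propan-2-yl)pent-3-en-1-yl}-2-methyl-7-oxo-2,3,4,7-tetrahydrooxepin-2-yl]-5-oxopentanoate, epimers at the phosphonate carbon | COC(=O)C(CCC(=O)[C@]1(C)CCC=C(CC/C(C(C)C)=C\CO[Si](c2ccccc2)(c2ccccc2)C(C)(C)C)C(=O)O1)P(=O)(OCC(F)(F)F)OCC(F)(F)F | intermediate
23 | the 5-hydroxy analogue of 22 (free (3E)-allylic alcohol) | COC(=O)C(CCC(=O)[C@]1(C)CCC=C(CC/C(C(C)C)=C\CO)C(=O)O1)P(=O)(OCC(F)(F)F)OCC(F)(F)F | intermediate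
24 | the 5-oxo analogue of 22 ((3E)-enal) | COC(=O)C(CCC(=O)[C@]1(C)CCC=C(CC/C(C(C)C)=C\C=O)C(=O)O1)P(=O)(OCC(F)(F)F)OCC(F)(F)F | intermediate
25 | ketoemblide | COC(=O)/C1=C\C=C(\C(C)C)CCC2=CCC[C@](C)(OC2=O)C(=O)CC1 | target

**Totals.** Total step count: 14. Longest linear sequence: 13 steps (steps 1–5 and 7–14; step 6 is a one-step branch).

**Steps most likely to fail**

Step 9 (Proposed new method). What may go wrong: incomplete enolisation or poor facial selectivity in the phase-transfer Michael addition, hydroxide attack or acyl migration at the α-acyloxy thioester, and polymerisation of acrolein. The fallback uses known chemistry, sets out from 10 and comes back at 17. The stereocentre is set by self-regeneration of a lactic acid stereocentre instead of catalysis. (R)-Lactic acid and pivalaldehyde (TsOH, pentane, water removal) give the cis acetal (2R,5R)-2-tert-butyl-5-methyl-1,3-dioxolan-4-one F1. Its lithium enolate (LiN(iPr)2, THF, −78 °C) is alkylated by 2-(2-bromoethyl)-1,3-dioxolane/DMPU anti to the tert-butyl group to give (2R,5S)-2-tert-butyl-5-[2-(1,3-dioxolan-2-yl)ethyl]-5-methyl-1,3-dioxolan-4-one F2. Me2AlSEt (from AlMe3 and ethanethiol) opens the acetal lactone to S-ethyl (2S)-4-(1,3-dioxolan-2-yl)-2-hydroxy-2-methylbutanethioate F3. The tertiary alcohol is acylated with 10 (N,N'-dicyclohexylcarbodiimide, DMAP, through the carboxyketene) to the mixed malonate F4. Aqueous CF3CO2H then removes the tert-butyl ester and the acetal to give 17 as the single (S)-isomer at the quaternary carbon, which is closed to 18 by the amine stage of step 9 (a Knoevenagel–Doebner condensation).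

Step 14. What may go wrong: oligomerisation at the concentrations needed, and isomerisation or self-condensation of the enal under the strongly basic conditions.

Step 10. What may go wrong: slow C–S activation at the hindered α-quaternary thioester and polymerisation of the vinyl ketone at the temperature needed. The fallback sets out from 18 and comes back at 20; it replaces the cross-coupling by a redox sequence. Fukuyama reduction (Et3SiH, Pd/C, acetone) gives the aldehyde (2S)-6-{(3E)-5-[(tert-butyldiphenylsilyl)oxy]-3-(propan-2-yl)pent-3-en-1-yl}-2-methyl-7-oxo-2,3,4,7-tetrahydrooxepine-2-carbaldehyde F5. Vinylmagnesium bromide at −78 °C adds to the aldehyde faster than to the hindered lactone and gives the allylic alcohol F6 as a mixture of carbinol epimers, which MnO2 oxidises to 20.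

**Further compounds**
F1 | step 9 | (2R,5R)-2-tert-butyl-5-methyl-1,3-dioxolan-4-one | C[C@H]1O[C@@H](C(C)(C)C)OC1=O
F2 | step 9 | (2R,5S)-2-tert-butyl-5-[2-(1,3-dioxolan-2-yl)ethyl]-5-methyl-1,3-dioxolan-4-one | C[C@@]1(CCC2OCCO2)O[C@@H](C(C)(C)C)OC1=O
F3 | step 9 | S-ethyl (2S)-4-(1,3-dioxolan-2-yl)-2-hydroxy-2-methylbutanethioate | CCSC(=O)[C@@](C)(O)CCC1OCCO1
F4 | step 9 | 1-tert-butyl 3-[(2S)-4-(1,3-dioxolan-2-yl)-1-(ethylsulfanyl)-2-methyl-1-oxobutan-2-yl] 2-{(3E)-5-[(tert-butyldiphenylsilyl)oxy]-3-(propan-2-yl)pent-3-en-1-yl}propanedioate | CCSC(=O)[C@@](C)(OC(=O)C(CC/C(C(C)C)=C\CO[Si](c1ccccc1)(c1ccccc1)C(C)(C)C)C(=O)OC(C)(C)C)CCC1OCCO1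
F5 | step 10 | (2S)-6-{(3E)-5-[(tert-butyldiphenylsilyl)oxy]-3-(propan-2-yl)pent-3-en-1-yl}-2-methyl-7-oxo-2,3,4,7-tetrahydrooxepine-2-carbaldehyde | O=C[C@]1(C)CCC=C(CC/C(C(C)C)=C\CO[Si](c2ccccc2)(c2ccccc2)C(C)(C)C)C(=O)O1
F6 | step 10 | (7S)-3-{(3E)-5-[(tert-butyldiphenylsilyl)oxy]-3-(propan-2-yl)pent-3-en-1-yl}-7-(1-hydroxyprop-2-en-1-yl)-7-methyl-6,7-dihydrooxepin-2(5H)-one | C=CC(O)[C@]1(C)CCC=C(CC/C(C(C)C)=C\CO[Si](c2ccccc2)(c2ccccc2)C(C)(C)C)C(=O)O1
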